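The route rests on cutting the cyclohexene ring at its tetrasubstituted C5=C10 alkene, which bears C4 and the C15 methyl. Ring-closing enyne metathesis of a 1,7-enyne joins a C8-bound methallyl group (C9, C10, C14) to a C4≡C5 alkyne: in one operation it closes the six-membered carbocycle at C5=C10 and moves the alkene methylene to C4 as the C4=C15 methylidene. The precursor is a cis-4,5-disubstituted γ-lactone with the methallyl group on C8 and, on C7, an R-configured propargylic alcohol (C6) whose alkyne ends in the silyl-protected C1–C3 chain. The C6 hydroxyl then relays chirality to C4 by directed hydrogenation; α-methylenation and acetylation finish the synthesis.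

Key step: step 8

Remarks on the chemistry:
- Atom numbers are those of the 1,10-seco-eudesmane skeleton: C1 (CH2OAc), C2, C3, C4 (bearing methyl C15), C5=C10 (C14 is the methyl on C10), C9, C8 (lactone oxygen), C7, C6 (OAc), C11=C13, C12 (lactone carbonyl).
- The target SMILES is read as having H6, H7 and H8 on one face of the carbocycle (6R, cis-fused lactone) and C4 as S; all descriptors below are derived from it.
- The precursor is reached from a chiral-pool β-hydroxy ester by anti-selective dianion alkylation; the succinate unit enters as ethyl bromoacetate and the methallyl unit as an isopropenyl Grignard reagent.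
- Solutions of LiN(iPr)2, n-BuLi and isopropenylmagnesium bromide are taken as bought.

Step 1
Reactants: 1 pent-4-yn-1-ol
Product: 2 tert-butyl(dimethyl)(pent-4-yn-1-yloxy)silane
Conditions: TBSCl, imidazole, CH2Cl2, 0 °C to rt
Reagents that add atoms: tert-butyl(chloro)dimethylsilane, CC(C)(C)[Si](C)(C)Cl
Why: Imidazole-promoted silyl ether formation on a primary alcohol, to which the terminal alkyne is inert.

Step 2
Reactants: 3 ethyl (3S)-4-chloro-3-hydroxybutanoate
Product: 4 ethyl 2-[(2S)-oxiran-2-yl]acetate
Conditions: Ag2O, DME, 60 °C, dark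
Reagents that add atoms: none
Why: Silver-oxide-promoted intramolecular Williamson etherification of the chlorohydrin gives the β,γ-epoxy ester without an alkoxide base, which would open it to the 4-hydroxycrotonate; the C–O bond at the stereocentre is kept, so its configuration is retained.

Step 3
Reactants: 4 ethyl 2-[(2S)-oxiran-2-yl]acetate; 5 isopropenylmagnesium bromide
Product: 6 ethyl (3R)-3-hydroxy-5-methylhex-5-enoate
Conditions: 5 (1.5 equiv), CuI (10 mol%), THF, −40 °C; aq NH4Cl
Reagents that add atoms: none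
Why: Copper-catalysed Grignard opening of a terminal epoxide at its CH2 carbon (SN2), which at −40 °C should outrun addition to the ester; the carbinol centre is untouched and its descriptor changes from S to R by priority only.

Step 4
Reactants: 6 ethyl (3R)-3-hydroxy-5-methylhex-5-enoate; 7 ethyl bromoacetate
Product: 8 diethyl (2R)-2-[(1R)-1-hydroxy-3-methylbut-3-en-1-yl]butanedioate
Conditions: LiN(iPr)2 (2.2 equiv), THF, −78 to −20 °C; 7, DMPU, −78 to −30 °C; AcOH, −78 °C
Reagents that add atoms: none
Why: Fráter–Seebach alkylation: the lithium-chelated alkoxide enolate dianion is alkylated by the bromoacetate on the face away from the C9 side chain, so the new C7 centre forms anti to the C8 oxygen (2R); the cold acetic acid quench limits lactonisation, which would in any case converge in step 5.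

Step 5
Reactants: 8 diethyl (2R)-2-[(1R)-1-hydroxy-3-methylbut-3-en-1-yl]butanedioate
Product: 10 (2R,3R)-2-(2-methylprop-2-en-1-yl)-5-oxooxolane-3-carboxylic acid, via hydroxy diacid 9 (not isolated)
Conditions: LiOH, THF/H2O, 0 °C to rt; 1 M HCl to pH 2, 0 °C; PPTS (cat.), CH2Cl2, rt
Reagents that add atoms: lithium hydroxide, [Li+].[OH-]
Why: Ester saponification followed by acid-promoted γ-lactonisation of the C8 hydroxyl onto the C12 acid (the C6 acid could only form a strained β-lactone); both are acyl substitutions that leave C7 and C8 untouched, so the anti diester should give the cis-disubstituted lactone.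

Step 6
Reactants: 10 (2R,3R)-2-(2-methylprop-2-en-1-yl)-5-oxooxolane-3-carboxylic acid; 2 tert-butyl(dimethyl)(pent-4-yn-1-yloxy)silane
Product: 14 (4R,5R)-4-(6-{[tert-butyl(dimethyl)silyl]oxy}hex-2-ynoyl)-5-(2-methylprop-2-en-1-yl)oxolan-2-one, via acid chloride 11 (not isolated), via lithium acetylide 12 (not isolated), via alkynylzinc chloride 13 (not isolated)
Conditions: 10, 1-chloro-N,N,2-trimethylprop-1-en-1-amine, CH2Cl2, 0 °C; separately 2, n-BuLi, THF, −78 °C, then ZnCl2, 0 °C; combine, Pd(PPh3)4 (5 mol%), THF, 0 °C to rt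
Reagents that add atoms: none
Why: Negishi acylation, the palladium-catalysed coupling of an acid chloride with an alkynylzinc halide: the acid chloride is made under neutral conditions and the weakly basic zinc acetylide should attack neither the lactone nor the C7–H, so the cis β-acyl lactone is expected to pass through without epimerisation or β-elimination.

Step 7
Reactants: 14 (4R,5R)-4-(6-{[tert-butyl(dimethyl)silyl]oxy}hex-2-ynoyl)-5-(2-methylprop-2-en-1-yl)oxolan-2-one
Product: 15 (4S,5R)-4-[(1R)-6-{[tert-butyl(dimethyl)silyl]oxy}-1-hydroxyhex-2-yn-1-yl]-5-(2-methylprop-2-en-1-yl)oxolan-2-one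
Conditions: Ru[(R,R)-TsDPEN](p-cymene) (2 mol%), iPrOH, rt
Reagents that add atoms: none
Why: Noyori asymmetric transfer hydrogenation of an alkynyl ketone under neutral conditions: the (R,R) catalyst, with the alkynyl group in the place usually held by an aryl group, should deliver hydride to the carbonyl face that gives the 6R alcohol under catalyst control; the change from 4R to 4S at C7 is a priority effect only.

Step 8
Reactants: 15 (4S,5R)-4-[(1R)-6-{[tert-butyl(dimethyl)silyl]oxy}-1-hydroxyhex-2-yn-1-yl]-5-(2-methylprop-2-en-1-yl)oxolan-2-one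
Product: 16 (3aS,4R,7aR)-5-(5-{[tert-butyl(dimethyl)silyl]oxy}pent-1-en-2-yl)-4-hydroxy-6-methyl-3a,4,7,7a-tetrahydro-1-benzofuran-2(3H)-one
Conditions: second-generation Grubbs catalyst RuCl2(=CHPh)(PCy3)(SIMes) (10 mol%), ethylene (1 atm), toluene (0.005 M), 80 °C
Reagents that add atoms: none
Why: Under ethylene the catalyst rests as the ruthenium methylidene, which adds across the C4≡C5 alkyne with its carbon on the less hindered C4 to give, by opening of the ruthenacyclobutene, a vinylcarbene at C5 that already carries the C4=C15 methylidene; [2+2] cycloaddition of this carbene to the C10=CH2 alkene and cycloreversion form C5=C10 and return the methylidene. The closest known reaction type is exo-mode ring-closing enyne metathesis of 1,7-enynes to 1-alkenylcyclohexenes, which has been extended with N-heterocyclic carbene catalysts to 1,1-disubstituted alkenes and thus to tetrasubstituted ring alkenes. The one ring formed, the carbocycle C5–C6–C7–C8–C9–C10, closes in exo mode as a six-membered ring with C4 left outside it. No stereocentre is created, and C6, C7 and C8 are not touched. The step needs the six-membered exo diene to win over the seven-membered endo diene (carbene at C4), over ethylene capture of the C5 carbene to an acyclic triene and over dimerisation. The substrate helps in three ways: the 1,1-disubstituted alkene cannot load the catalyst, so the reaction must start at the alkyne; the branched C6 carbinol steers the metal to C5; and the cis lactone holds the two arms on one face, four atoms apart, so that closure should be fast at high dilution.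

Step 9
Reactants: 16 (3aS,4R,7aR)-5-(5-{[tert-butyl(dimethyl)silyl]oxy}pent-1-en-2-yl)-4-hydroxy-6-methyl-3a,4,7,7a-tetrahydro-1-benzofuran-2(3H)-one
Product: 17 (3aS,4R,7aR)-5-[(2S)-5-{[tert-butyl(dimethyl)silyl]oxy}pentan-2-yl]-4-hydroxy-6-methyl-3a,4,7,7a-tetrahydro-1-benzofuran-2(3H)-one
Conditions: [Rh(nbd)(dppb)]BF4 (10 mol%), H2 (50 atm), CH2Cl2, rt
Reagents that add atoms: none
Why: Hydroxyl-directed hydrogenation with a cationic rhodium diphosphine catalyst: rhodium bound to the C6 hydroxyl should reduce only the 1,1-disubstituted C4=C15 alkene of the twisted diene (the tetrasubstituted C5=C10 alkene is inert to this catalyst), adding hydrogen to the alkene face turned toward C6 in the rotamer that keeps the methylidene on the hydroxyl side of the ring, which sets C4 as S; high hydrogen pressure suppresses alkene migration.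

Step 10
Reactants: 17 (3aS,4R,7aR)-5-[(2S)-5-{[tert-butyl(dimethyl)silyl]oxy}pentan-2-yl]-4-hydroxy-6-methyl-3a,4,7,7a-tetrahydro-1-benzofuran-2(3H)-one
Product: 18 (3aR,4R,7aR)-5-[(2S)-5-{[tert-butyl(dimethyl)silyl]oxy}pentan-2-yl]-6-methyl-4-[(triethylsilyl)oxy]-3a,4,7,7a-tetrahydro-1-benzofuran-2(3H)-one
Conditions: TESOTf, 2,6-lutidine, CH2Cl2, −78 to 0 °C
Reagents that add atoms: triethylsilyl trifluoromethanesulfonate, CC[Si](CC)(CC)OS(=O)(=O)C(F)(F)F
Why: Silyl triflate silylation of a hindered secondary allylic alcohol; it masks the C6 hydroxyl, which as an alkoxide in step 11 would attack the lactone carbonyl and scramble the lactone between O6 and O8.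

Step 11
Reactants: 18 (3aR,4R,7aR)-5-[(2S)-5-{[tert-butyl(dimethyl)silyl]oxy}pentan-2-yl]-6-methyl-4-[(triethylsilyl)oxy]-3a,4,7,7a-tetrahydro-1-benzofuran-2(3H)-one
Product: 21 (3aR,4R,7aR)-5-[(2S)-5-{[tert-butyl(dimethyl)silyl]oxy}pentan-2-yl]-6-methyl-3-methylidene-4-[(triethylsilyl)oxy]-3a,4,7,7a-tetrahydro-1-benzofuran-2(3H)-one, via Mannich base 19 (not isolated), via ammonium iodide 20 (not isolated)
Conditions: LiN(iPr)2, THF, −78 °C; CH2=NMe2+ I−, −78 °C to rt; MeI, THF, rt; NaHCO3, H2O/CH2Cl2, rt
Reagents that add atoms: dimethyl(methylidene)ammonium iodide, C=[N+](C)C.[I-]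
Why: α-Methylenation of a lactone by the Mannich route: the lithium enolate at C11 is aminomethylated by the iminium salt, N-methylation gives the ammonium salt, and mild base brings about Hofmann-type elimination to the exocyclic alkene; C11 ends as sp2, so its transient configuration is immaterial, and C7 is not enolisable.

Step 12
Reactants: 21 (3aR,4R,7aR)-5-[(2S)-5-{[tert-butyl(dimethyl)silyl]oxy}pentan-2-yl]-6-methyl-3-methylidene-4-[(triethylsilyl)oxy]-3a,4,7,7a-tetrahydro-1-benzofuran-2(3H)-one
Product: 22 (3aS,4R,7aR)-4-hydroxy-5-[(2S)-5-hydroxypentan-2-yl]-6-methyl-3-methylidene-3a,4,7,7a-tetrahydro-1-benzofuran-2(3H)-one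
Conditions: HF·pyridine, pyridine, THF, 0 °C to rt
Reagents that add atoms: none
Why: Fluoride-mediated cleavage of both silyl ethers under buffered, weakly acidic conditions that should spare the α-methylene lactone and not set off translactonisation.

Step 13
Reactants: 22 (3aS,4R,7aR)-4-hydroxy-5-[(2S)-5-hydroxypentan-2-yl]-6-methyl-3-methylidene-3a,4,7,7a-tetrahydro-1-benzofuran-2(3H)-one
Product: 23 (4S)-4-[(3aR,4R,7aR)-4-(acetyloxy)-6-methyl-3-methylidene-2-oxo-2,3,3a,4,7,7a-hexahydro-1-benzofuran-5-yl]pentyl acetate (1,6-O,O-diacetylbritannilactone)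
Conditions: Ac2O, pyridine, DMAP (cat.), CH2Cl2, 0 °C to rt
Reagents that add atoms: acetic anhydride, CC(=O)OC(C)=O
Why: Acylation of the primary and the secondary allylic hydroxyl with acetic anhydride under nucleophilic catalysis; no stereocentre is involved.

Compound list
1 | pent-4-yn-1-ol | C#CCCCO | starting material
2 | tert-butyl(dimethyl)(pent-4-yn-1-yloxy)silane | C#CCCCO[Si](C)(C)C(C)(C)C | intermediate
3 | ethyl (3S)-4-chloro-3-hydroxybutanoate | CCOC(=O)C[C@H](O)CCl | starting material
4 | ethyl 2-[(2S)-oxiran-2-yl]acetate | CCOC(=O)C[C@H]1CO1 | intermediate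
5 | isopropenylmagnesium bromide | C=C(C)[Mg]Br | starting material
6 | ethyl (3R)-3-hydroxy-5-methylhex-5-enoate | CCOC(=O)C[C@H](O)CC(C)=C | intermediate
7 | ethyl bromoacetate | CCOC(=O)CBr | starting material
8 | diethyl (2R)-2-[(1R)-1-hydroxy-3-methylbut-3-en-1-yl]butanedioate | CCOC(=O)C[C@@H](C(=O)OCC)[C@H](O)CC(C)=C | intermediate
9 | (2R)-2-[(1R)-1-hydroxy-3-methylbut-3-en-1-yl]butanedioic acid (formed as its dilithium salt) | OC(=O)C[C@@H](C(O)=O)[C@H](O)CC(C)=C | intermediate (not isolated)
10 | (2R,3R)-2-(2-methylprop-2-en-1-yl)-5-oxooxolane-3-carboxylic acid | O=C1C[C@@H](C(=O)O)[C@@H](CC(C)=C)O1 | intermediate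
11 | (2R,3R)-2-(2-methylprop-2-en-1-yl)-5-oxooxolane-3-carbonyl chloride | O=C1C[C@@H](C(=O)Cl)[C@@H](CC(C)=C)O1 | intermediate (not isolated)
12 | (5-{[tert-butyl(dimethyl)silyl]oxy}pent-1-yn-1-yl)lithium | [Li]C#CCCCO[Si](C)(C)C(C)(C)C | intermediate (not isolated)
13 | chloro(5-{[tert-butyl(dimethyl)silyl]oxy}pent-1-yn-1-yl)zinc | Cl[Zn]C#CCCCO[Si](C)(C)C(C)(C)C | intermediate (not isolated)
14 | (4R,5R)-4-(6-{[tert-butyl(dimethyl)silyl]oxy}hex-2-ynoyl)-5-(2-methylprop-2-en-1-yl)oxolan-2-one | O=C1C[C@@H](C(=O)C#CCCCO[Si](C)(C)C(C)(C)C)[C@@H](CC(C)=C)O1 | intermediate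
15 | (4S,5R)-4-[(1R)-6-{[tert-butyl(dimethyl)silyl]oxy}-1-hydroxyhex-2-yn-1-yl]-5-(2-methylprop-2-en-1-yl)oxolan-2-one | O=C1C[C@@H]([C@@H](O)C#CCCCO[Si](C)(C)C(C)(C)C)[C@@H](CC(C)=C)O1 | intermediate (precursor of the key step)
16 | (3aS,4R,7aR)-5-(5-{[tert-butyl(dimethyl)silyl]oxy}pent-1-en-2-yl)-4-hydroxy-6-methyl-3a,4,7,7a-tetrahydro-1-benzofuran-2(3H)-one | C1C(=O)O[C@@H]2CC(C)=C(C(=C)CCCO[Si](C)(C)C(C)(C)C)[C@H](O)[C@H]12 | intermediate (product of the key step)
17 | (3aS,4R,7aR)-5-[(2S)-5-{[tert-butyl(dimethyl)silyl]oxy}pentan-2-yl]-4-hydroxy-6-methyl-3a,4,7,7a-tetrahydro-1-benzofuran-2(3H)-one | C1C(=O)O[C@@H]2CC(C)=C([C@@H](C)CCCO[Si](C)(C)C(C)(C)C)[C@H](O)[C@H]12 | intermediate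
18 | (3aR,4R,7aR)-5-[(2S)-5-{[tert-butyl(dimethyl)silyl]oxy}pentan-2-yl]-6-methyl-4-[(triethylsilyl)oxy]-3a,4,7,7a-tetrahydro-1-benzofuran-2(3H)-one | C1C(=O)O[C@@H]2CC(C)=C([C@@H](C)CCCO[Si](C)(C)C(C)(C)C)[C@H](O[Si](CC)(CC)CC)[C@H]12 | intermediate
19 | (3aR,4R,7aR)-5-[(2S)-5-{[tert-butyl(dimethyl)silyl]oxy}pentan-2-yl]-3-[(dimethylamino)methyl]-6-methyl-4-[(triethylsilyl)oxy]-3a,4,7,7a-tetrahydro-1-benzofuran-2(3H)-one (C3 epimers) | CN(C)CC1C(=O)O[C@@H]2CC(C)=C([C@@H](C)CCCO[Si](C)(C)C(C)(C)C)[C@H](O[Si](CC)(CC)CC)[C@H]12 | intermediate (not isolated)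
20 | trimethylammonium iodide of 19 (N-methylated at the dimethylamino group) | C[N+](C)(C)CC1C(=O)O[C@@H]2CC(C)=C([C@@H](C)CCCO[Si](C)(C)C(C)(C)C)[C@H](O[Si](CC)(CC)CC)[C@H]12.[I-] | intermediate (not isolated)
21 | (3aR,4R,7aR)-5-[(2S)-5-{[tert-butyl(dimethyl)silyl]oxy}pentan-2-yl]-6-methyl-3-methylidene-4-[(triethylsilyl)oxy]-3a,4,7,7a-tetrahydro-1-benzofuran-2(3H)-one | C=C1C(=O)O[C@@H]2CC(C)=C([C@@H](C)CCCO[Si](C)(C)C(C)(C)C)[C@H](O[Si](CC)(CC)CC)[C@H]12 | intermediate
22 | (3aS,4R,7aR)-4-hydroxy-5-[(2S)-5-hydroxypentan-2-yl]-6-methyl-3-methylidene-3a,4,7,7a-tetrahydro-1-benzofuran-2(3H)-one | C=C1C(=O)O[C@@H]2CC(C)=C([C@@H](C)CCCO)[C@H](O)[C@H]12 | intermediate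
23 | (4S)-4-[(3aR,4R,7aR)-4-(acetyloxy)-6-methyl-3-methylidene-2-oxo-2,3,3a,4,7,7a-hexahydro-1-benzofuran-5-yl]pentyl acetate | C=C1C(=O)O[C@@H]2CC(C)=C([C@@H](C)CCCOC(C)=O)[C@H](OC(C)=O)[C@H]12 | target

Total step count: 13. Longest linear sequence: 12 steps (steps 2 to 13, from 3); step 1 is a one-step side branch.

Steps most likely to fail

1. Step 8. The C5 vinylcarbene may be captured by ethylene before it closes onto the hindered 1,1-disubstituted alkene, or the methylidene may add with the opposite regiochemistry and lead to the seven-membered endo diene. The fallback splits the event into two known metatheses and sets out from 15. Alkyne–ethylene cross-metathesis (RuCl2(=CHPh)(PCy3)(SIMes), ethylene 4 atm, CH2Cl2, 40 °C) is run deliberately to completion to give the triene (4S,5R)-4-[(1R)-6-{[tert-butyl(dimethyl)silyl]oxy}-1-hydroxy-2,3-dimethylidenehexyl]-5-(2-methylprop-2-en-1-yl)oxolan-2-one F1. Both regiochemical modes of insertion converge on this compound. Ring-closing olefin metathesis between the C5 methylidene and the methallyl alkene then follows, with the less hindered complex RuCl2(=CH-C6H4-2-OiPr)(L), L = 1,3-bis(2-methylphenyl)imidazolidin-2-ylidene, in toluene at 80 °C under an argon sparge that removes ethylene. Six-membered closure should be preferred over the seven-membered alternative through the C4 methylidene, and the sequence comes back to the route at 16.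

2. Step 9. Facial selectivity at C4 may be poor if the diene does not react through the rotamer assumed, and the alkene may migrate before it is reduced. The fallback replaces substrate direction by catalyst control and sets out from 16. The C6 hydroxyl is silylated first (TESOTf, 2,6-lutidine, CH2Cl2) to give (3aR,4R,7aR)-5-(5-{[tert-butyl(dimethyl)silyl]oxy}pent-1-en-2-yl)-6-methyl-4-[(triethylsilyl)oxy]-3a,4,7,7a-tetrahydro-1-benzofuran-2(3H)-one F2. The 1,1-disubstituted alkene is then hydrogenated with a chiral iridium phosphino-oxazoline complex, [Ir(cod)(tBu-PHOX)]B[3,5-(CF3)2C6H3]4 (H2 50 atm, CH2Cl2, rt), the ligand enantiomer being chosen in a small screen. The tetrasubstituted ring alkene should stay intact, and the fallback comes back to the route at 18, so that step 10 is no longer needed.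

3. Step 6. The cis β-acyl lactone may epimerise at C7 to the trans series, or open by β-elimination of the carboxylate, at the acid chloride or acyl-palladium stage. The fallback avoids both species and sets out from 10. Amide coupling (EDC·HCl, MeNHOMe·HCl, N-methylmorpholine, CH2Cl2, 0 °C) gives (2R,3R)-N-methoxy-N-methyl-2-(2-methylprop-2-en-1-yl)-5-oxooxolane-3-carboxamide F3. Lithium acetylide 12 (1.05 equiv, THF, −78 °C) is then added to it and the mixture is quenched cold with acid; the chelated tetrahedral adduct should release the ketone only on work-up. Competing attack on the lactone carbonyl is the weakness of this variant. It comes back to the route at 14.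

Further compounds
F1 | step 8 | (4S,5R)-4-[(1R)-6-{[tert-butyl(dimethyl)silyl]oxy}-1-hydroxy-2,3-dimethylidenehexyl]-5-(2-methylprop-2-en-1-yl)oxolan-2-one | O=C1C[C@@H]([C@@H](O)C(=C)C(=C)CCCO[Si](C)(C)C(C)(C)C)[C@@H](CC(C)=C)O1
F2 | step 9 | (3aR,4R,7aR)-5-(5-{[tert-butyl(dimethyl)silyl]oxy}pent-1-en-2-yl)-6-methyl-4-[(triethylsilyl)oxy]-3a,4,7,7a-tetrahydro-1-benzofuran-2(3H)-one | C1C(=O)O[C@@H]2CC(C)=C(C(=C)CCCO[Si](C)(C)C(C)(C)C)[C@H](O[Si](CC)(CC)CC)[C@H]12
F3 | step 6 | (2R,3R)-N-methoxy-N-methyl-2-(2-methylprop-2-en-1-yl)-5-oxooxolane-3-carboxamide | O=C1C[C@@H](C(=O)N(C)OC)[C@@H](CC(C)=C)O1
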